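Labdane numbering is used for all decalins: ring A is C1–C2–C3–C4–C5–C10, ring B is C5–C6–C7–C8–C9–C10, C11–C15 is the chain on C9 with C16 the methyl on C13, C17 is the methylene on C8, C18 the methyl and C19 the ester carbon on C4, C20 the methyl on C10.

## Analysis of the target

Target 31 is a trans-fused decalin of the labdane type with an exocyclic C8=C17 alkene, a (12E)-3-methylpenta-2,4-dienyl chain on C9, an acetoxy group on C1 and a methyl ester (C19) on C4. It has five stereocentres, (1S,4R,5S,9R,10S) in labdane numbering, two of them quaternary (C4 and C10). The C20 methyl is axial, the C19 ester is axial on the same face (1,3-diaxial to C20), the C1 acetoxy group is equatorial and cis to C20, and the C9 chain is equatorial and cis to C20. H5 and H9 are axial on the opposite face. The conjugated diene and the exocyclic alkene are sensitive to acid and oxidants, and the secondary acetate to strong base, hydride and hard nucleophiles. The axial tertiary ester is hindered and robust. The hard points are the two quaternary carbons in a 1,3-relation on ring A, the C9 stereocentre wedged between quaternary C10 and sp2 C8, and the peri crowding between the C1 oxygen and C11. The strategy rests on one relation: the C1 oxygen is 1,5 to the C19 carbonyl carbon through C2, C3 and C4. That is the pattern a Michael addition leaves behind, so ring A can be closed between C2 and C3 from a methyl ketone on C10 and an acrylate on C5, and the enolate left at C4 can take the C18 methyl in the same flask.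

## Retrosynthetic reasoning

**Diene (31 to 27).** The acid-sensitive diene is made last. C14=C15 is cut by a Wittig methylenation of enal 29 with the ylide from 30. C12=C13 is cut by a Wittig reaction of aldehyde 27 with stabilised ylide 28, which gives the E-trisubstituted alkene reliably. Each olefination forms one double bond, so the geometry at C12 is fixed before the terminal vinyl group exists.

**C12 oxidation level (27 to 24).** Aldehyde 27 comes from alcohol 26, and 26 from anti-Markovnikov hydroboration of the vinyl group in 24. An alkylborane partner for the C9–C11 coupling would bring C12 in as a plain methylene and leave only a late dehydration to reach the C12=C13 alkene, which controls neither position nor geometry. A vinyl group is therefore coupled, and C12 is raised to the aldehyde afterwards.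

**C9 stereocentre and C8=C17 (24 to 20).** C9 sits next to quaternary C10, so it is not set by alkylation. The C9–H bond and the exocyclic alkene are cut together: a reductive 1,3-transposition of tosylhydrazone 21 through an allylic diazene moves the C8=C9 alkene of dienal 20 to C8=C17. The hydrogen is passed to C9 inside the molecule, on the face away from the axial C20 methyl. One operation thus gives both the alkene position and the C9 configuration.

**C9–C11 and C8–C17 (20 to 17).** C9–C11 is cut by a Suzuki–Miyaura coupling of bromo enal 18 with vinylboronate 19. In 18 both C17 and the C9 halide come from ketone 17 in one Vilsmeier-type bromoformylation. Formylating C8 and then sulfonylating would put the leaving group on the formyl oxygen. The iminium route instead places the halide at C9 and the formyl carbon at C8 without ambiguity, because the ketone enolises only toward C8.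

**Ring A oxygen (17 to 14).** Ketone 17 comes from ketal 16, acetate 16 from alcohol 15, and 15 from hydride reduction of keto ester 14. The reduction is done while C9 is masked, so only C1 reacts, and the axial C20 methyl steers hydride to the face that gives the equatorial alcohol. The acetate of the target is put on at once, because no later step uses strong base or hydride. This saves a protection, a deprotection and a late acylation.

**Key disconnection (14 to 10 and 11).** C2–C3 and C4–C18 are cut. Forward, the enolate of the acetyl group on C10 of keto acrylate 10 must add to the acrylate CH2 on C5 and close ring A. The ester enolate formed at C4 must then be methylated by 11 from the equatorial side. This makes one ring, two skeletal bonds and the C4 stereocentre. The trans ring fusion follows from the trans arrangement of the two arms in 10.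

**Acrylate (10 to 6).** The acrylate is an oxidised isopropenyl group. Ester 10 comes from acid 9, 9 from keto enal 8, 8 from diol 7, and 7 from selenium-mediated allylic oxidation of the isopropenyl methyl of hydroxy ketal 6. The carbinol carbon is oxidised to the acetyl group in the same operation that makes the enal.

**Ring B core (6 to 1, 2 and 3).** The ketal of 6 is put on aldol adduct 5 so that later only the acetyl group can enolise. C5–C4 and C10–C1 are cut together: copper-catalysed asymmetric conjugate addition of Grignard reagent 2 to enone 1 sets C5, and the enolate is trapped with acetaldehyde 3 anti to the new substituent. This creates quaternary C10 and the trans relation that later becomes the ring fusion.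

## Alternatives that were turned down

**Alternative 1:** Disconnection of C3–C4 and C5–C10 by an intramolecular Diels–Alder reaction. On heating, the Z-enoate of the open-chain triene A2 would add across its 2-silyloxy diene to give the trans-octalin silyl enol ether A1.
- For: rings A and B and the centres C4, C5 and C10 come in one step, and A1 already carries the C8 methylene and a two-carbon stub on C9. On step economy after the key step this alternative is stronger, since the chosen route spends eleven steps after step 7 on C8, C9 and the chain.
- Against: the diene terminus C10 is fully substituted and carries its methyl group on the inside of the s-cis diene, and the dienophile carbon C4 is also fully substituted. Two quaternary carbons must form in one cycloaddition, so high temperature is needed and 1,5-hydrogen shifts in the Z-diene compete.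
- Against: C9–H in A2 is stereogenic and doubly allylic, so it can isomerise on heating, and it has to control both face and endo/exo selectivity. C1 emerges as an enol ether, so the carbinol still has to be set by reduction. A2 itself needs a tetrasubstituted enol ether of defined geometry, a Z-enoate and the C9 centre, so it is long to make.
- Comparison: the chosen route gives up convergence. In its place it offers stereocentres set one at a time by simple substrate control and a six-step precursor.

**Alternative 2:** Disconnection of C9–C10 and C7–C8 by an ester-tethered intramolecular Diels–Alder reaction. On heating, the alkynoate on the C1 oxygen of vinylcyclohexenyl ester A4 would add across the diene to give the tricyclic alkylidene lactone A3.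
- For: quaternary C10 is formed intramolecularly, C11 and C17 arrive with the dienophile, and the only quaternary stereocentre in A4 is C4 on a monocycle. In delivering C11 and C17 together it is stronger than the chosen route.
- Against: the five-membered tether forces the C1 oxygen cis to C9, which is trans to C20. That is the opposite of the target, so C1 would have to be inverted by oxidation and reduction after opening the lactone.
- Against: C5 is left as an alkene that must be hydrogenated from the correct face, C11 arrives at the acid oxidation level, and the C8=C9 alkene still needs the transposition. Esters also prefer the conformation that turns the alkyne away from the diene, so forcing conditions are needed.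
- Comparison: the chosen route gets C1 and the ring fusion right directly and has no oxidation-level detour at C11.

**Alternative 3:** Disconnection of C10–C20. A silylmethyl radical, made from the bromomethylsilyl ether A6 of a C1 allylic alcohol, would add 5-exo to C10 of the C5=C10 alkene and give oxasilolane A5 after hydrogen transfer to C5.
- For: the tether guarantees C20 cis to the C1 oxygen, as in the target. That relation is enforced by ring size, which is at least as strong as the hydride face selectivity the chosen route relies on.
- Against: the radical must attack a fully substituted alkene carbon to make a quaternary centre, so it competes with simple reduction. The ring fusion depends on hydrogen transfer to a tertiary C5 radical flanked by two quaternary carbons, which is not secure.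
- Against: in A5 C9 is a bare methylene between quaternary C10 and the C8 ketal. Introducing the chain there needs enolisation of a C8 ketone toward the hindered side, and the silicon still has to be replaced by hydrogen.
- Comparison: the chosen route has C20 in the first starting material, C9 as a carbonyl from the start, and a trans fusion by construction.

Key step: step 7

Assumption 1: the ligand antipode written in step 1 is taken to give the (3R)-enolate 4; if the sense of induction is the opposite, its mirror image is used.
Assumption 2: 5, 6 and 7 are mixtures of epimers at the carbinol carbon (the later C1); this centre becomes planar in step 4.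

## Route

Step 1
Reactants: 1 2-methylcyclohex-2-en-1-one; 2 isopropenylmagnesium bromide; 3 acetaldehyde
Product: 5 (2S,3R)-2-(1-hydroxyethyl)-2-methyl-3-(prop-1-en-2-yl)cyclohexan-1-one (both carbinol epimers), via bromomagnesium enolate 4 (not isolated)
Conditions: CuBr·SMe2 (5 mol%), (R)-1-[(Sp)-2-(diphenylphosphino)ferrocenyl]ethyldicyclohexylphosphine (6 mol%), tBuOMe, −78 → −40 °C; MeCHO, −78 °C; aq. NH4Cl
Reagents that add atoms: isopropenylmagnesium bromide 2, CC(=C)[Mg]Br; acetaldehyde 3, CC=O
Why: Copper-catalysed asymmetric conjugate addition of a Grignard reagent to a cyclic enone sets C5 under ligand control; enolate 4 then adds to acetaldehyde (aldol reaction) on the face anti to the neighbouring isopropenyl group, which makes quaternary C10 with the hydroxyethyl arm trans to the isopropenyl arm. The carbinol centre is not controlled and is erased in step 4.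

Step 2
Reactants: 5 (2S,3R)-2-(1-hydroxyethyl)-2-methyl-3-(prop-1-en-2-yl)cyclohexan-1-one
Product: 6 1-[(6S,7R)-6-methyl-7-(prop-1-en-2-yl)-1,4-dioxaspiro[4.5]decan-6-yl]ethan-1-ol
Conditions: HOCH2CH2OH, PPTS (cat.), PhH, reflux, Dean–Stark
Reagents that add atoms: ethylene glycol, OCCO
Why: Acid-catalysed ketalisation with azeotropic removal of water; the weak acid should leave the isopropenyl group and the β-hydroxy ketone alone. The ketal masks C9 so that later only the acetyl group can enolise.

Step 3
Reactants: 6 1-[(6S,7R)-6-methyl-7-(prop-1-en-2-yl)-1,4-dioxaspiro[4.5]decan-6-yl]ethan-1-ol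
Product: 7 2-[(6S,7R)-6-(1-hydroxyethyl)-6-methyl-1,4-dioxaspiro[4.5]decan-7-yl]prop-2-en-1-ol
Conditions: SeO2 (0.3 equiv), tBuOOH, CH2Cl2, rt; then NaBH4, MeOH, 0 °C
Reagents that add atoms: selenium dioxide, O=[Se]=O (oxygen carrier); tert-butyl hydroperoxide, CC(C)(C)OO (terminal oxygen source)
Why: Selenium dioxide allylic oxidation (ene reaction, then 2,3-sigmatropic shift) of a 1,1-disubstituted alkene; the methyl hydrogens are far more accessible than the ring methine C5–H, which is shielded by quaternary C10, so oxygen should enter at the methyl carbon (C19). The borohydride work-up returns any enal to 7.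

Step 4
Reactants: 7 2-[(6S,7R)-6-(1-hydroxyethyl)-6-methyl-1,4-dioxaspiro[4.5]decan-7-yl]prop-2-en-1-ol
Product: 8 2-[(6S,7R)-6-acetyl-6-methyl-1,4-dioxaspiro[4.5]decan-7-yl]prop-2-enal
Conditions: (COCl)2, DMSO, CH2Cl2, −78 °C; Et3N, −78 → 0 °C
Reagents that add atoms: none
Why: Swern oxidation; both hydroxyl groups are turned into alkoxysulfonium ions before base is added, so aldehyde and ketone appear together and no hydroxy aldehyde is left to close to a lactol and be oxidised to a lactone.

Step 5
Reactants: 8 2-[(6S,7R)-6-acetyl-6-methyl-1,4-dioxaspiro[4.5]decan-7-yl]prop-2-enal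
Product: 9 2-[(6S,7S)-6-acetyl-6-methyl-1,4-dioxaspiro[4.5]decan-7-yl]prop-2-enoic acid
Conditions: NaClO2, NaH2PO4, 2-methylbut-2-ene, tBuOH/H2O, 0 °C → rt
Reagents that add atoms: sodium chlorite, [Na+].[O-]Cl=O
Why: Pinnick oxidation of a 2-substituted acrolein to the acrylic acid; the alkene scavenger removes hypochlorous acid, and ketone, ketal and acrylic alkene are inert.

Step 6
Reactants: 9 2-[(6S,7S)-6-acetyl-6-methyl-1,4-dioxaspiro[4.5]decan-7-yl]prop-2-enoic acid
Product: 10 methyl 2-[(6S,7S)-6-acetyl-6-methyl-1,4-dioxaspiro[4.5]decan-7-yl]prop-2-enoate
Conditions: Me3SiCHN2, PhMe/MeOH, 0 °C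
Reagents that add atoms: trimethylsilyldiazomethane, C[Si](C)(C)C=[N+]=[N-]
Why: Methyl ester formation with trimethylsilyldiazomethane under neutral conditions, which avoids any base that could start the Michael closure early.

Step 7
Reactants: 10 methyl 2-[(6S,7S)-6-acetyl-6-methyl-1,4-dioxaspiro[4.5]decan-7-yl]prop-2-enoate; 11 iodomethane
Product: 14 methyl 9,9-(ethylenedioxy)-4,10-dimethyl-1-oxo-trans-decalin-4-carboxylate (ester axial; cis to C20), via potassium ketone enolate 12 (not isolated), via potassium ester enolate 13 (not isolated)
Conditions: KN(SiMe3)2 (1.05 equiv), THF, −78 → −40 °C; then MeI (5 equiv), −78 → 0 °C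
Reagents that add atoms: iodomethane 11, CI
Why: KN(SiMe3)2 removes a proton from the acetyl methyl, the only acidic position next to the ketone because C10 is quaternary and C9 is a ketal, to give enolate 12. Its carbon terminus C2 adds to the unsubstituted acrylate carbon C3; the closest known reaction type is the intramolecular Michael addition of a ketone enolate to a 2-substituted acrylate. Ring A closes in the 6-endo-trig mode through a chair-like array C2–C1–C10–C5–C4–C3 in which both arms are equatorial on ring B, so the trans relation set in step 1 becomes the trans ring fusion and the closure itself creates no stereocentre. The closure leaves ester enolate 13, which is methylated at C4 by 11 (enolate alkylation). The one new stereocentre, C4, is controlled by the axial C20 methyl, which blocks the axial face in a 1,3-diaxial sense, so the electrophile enters equatorially and the ester ends axial and cis to C20. The step needs carbon attack at C3 in preference to Claisen-type attack on the ester carbonyl C19 or attack through oxygen; the soft potassium enolate and the exposed CH2 terminus should secure this. It also needs methylation of 13 before it exchanges a proton with the new C2 methylene; one equivalent of base, low temperature and an excess of 11 should secure this.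

Step 8
Reactants: 14 methyl 9,9-(ethylenedioxy)-4,10-dimethyl-1-oxo-trans-decalin-4-carboxylate
Product: 15 methyl 9,9-(ethylenedioxy)-1-hydroxy-4,10-dimethyl-trans-decalin-4-carboxylate (OH equatorial; cis to C20)
Conditions: NaBH4, MeOH, 0 °C
Reagents that add atoms: none
Why: Hydride reduction of a cyclohexanone; the axial C20 methyl blocks the equatorial trajectory, so hydride should enter axially from the face of H5 and give the equatorial C1 alcohol cis to C20. The hindered tertiary ester and the ketal are not touched.

Step 9
Reactants: 15 methyl 9,9-(ethylenedioxy)-1-hydroxy-4,10-dimethyl-trans-decalin-4-carboxylate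
Product: 16 methyl 1-acetoxy-9,9-(ethylenedioxy)-4,10-dimethyl-trans-decalin-4-carboxylate
Conditions: Ac2O, DMAP, Et3N, CH2Cl2, rt
Reagents that add atoms: acetic anhydride, CC(=O)OC(C)=O
Why: Nucleophile-catalysed acylation of a hindered secondary alcohol; the acetate of the target is installed here because no later step is strongly basic or hydridic.

Step 10
Reactants: 16 methyl 1-acetoxy-9,9-(ethylenedioxy)-4,10-dimethyl-trans-decalin-4-carboxylate
Product: 17 methyl 1-acetoxy-4,10-dimethyl-9-oxo-trans-decalin-4-carboxylate
Conditions: 1 M HCl, THF, rt → 40 °C
Reagents that add atoms: water, O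
Why: Acid hydrolysis of the dioxolane; the β-acetoxy ketone cannot eliminate because C10 carries no hydrogen, and both esters are stable to dilute acid.

Step 11
Reactants: 17 methyl 1-acetoxy-4,10-dimethyl-9-oxo-trans-decalin-4-carboxylate
Product: 18 methyl 1-acetoxy-9-bromo-8-formyl-4,10-dimethyl-trans-octal-8-ene-4-carboxylate (C8=C9 alkene)
Conditions: PBr3, DMF, CHCl3, 0 → 60 °C; aq. NaHCO3
Reagents that add atoms: N,N-dimethylformamide, CN(C)C=O; phosphorus tribromide, BrP(Br)Br; water, O
Why: Vilsmeier–Haack bromoformylation; the enol of the C9 ketone can form only toward C8, the iminium carbon becomes C17 and bromide replaces the activated C9 oxygen, so halide and formyl group are placed without ambiguity.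

Step 12
Reactants: 18 methyl 1-acetoxy-9-bromo-8-formyl-4,10-dimethyl-trans-octal-8-ene-4-carboxylate; 19 4,4,5,5-tetramethyl-2-vinyl-1,3,2-dioxaborolane
Product: 20 methyl 1-acetoxy-8-formyl-4,10-dimethyl-9-vinyl-trans-octal-8-ene-4-carboxylate
Conditions: 19, PdCl2(dppf) (5 mol%), CsF, 1,4-dioxane, 80 °C
Reagents that add atoms: 4,4,5,5-tetramethyl-2-vinyl-1,3,2-dioxaborolane 19, C=CB1OC(C)(C)C(C)(C)O1
Why: Suzuki–Miyaura coupling that forms C9–C11; the C9–Br bond of a β-bromo enal adds readily to palladium, and fluoride activation of the boronate avoids aqueous base and spares the acetate.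

Step 13
Reactants: 20 methyl 1-acetoxy-8-formyl-4,10-dimethyl-9-vinyl-trans-octal-8-ene-4-carboxylate
Product: 21 (E)-tosylhydrazone of 20 at C17
Conditions: TsNHNH2, THF, rt
Reagents that add atoms: 4-methylbenzenesulfonohydrazide, Cc1ccc(cc1)S(=O)(=O)NN
Why: Condensation of the aldehyde with the sulfonyl hydrazide; any 2H-pyran valence isomer of the cis-dienal is in equilibrium with the aldehyde and is drained by the condensation. 21 is used at once.

Step 14
Reactants: 21 (E)-tosylhydrazone of 20 at C17
Product: 24 methyl 1-acetoxy-4,10-dimethyl-8-methylidene-9-vinyl-trans-decalin-4-carboxylate (H9 axial; vinyl equatorial and cis to C20), via allylic tosylhydrazine 22 (not isolated), via allylic diazene 23 (not isolated)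
Conditions: catecholborane, CHCl3, 0 °C; then NaOAc·3H2O, 60 °C
Reagents that add atoms: none
Why: Reductive 1,3-transposition of an unsaturated tosylhydrazone: catecholborane reduces C=N to 22, acetate expels sulfinate to give diazene 23, and a retro-ene loss of N2 moves the alkene to C8=C17 while passing hydrogen to C9. The hydrogen should be delivered on the face opposite the axial C20 methyl, so H9 is axial and the vinyl group equatorial, cis to C20.

Step 15
Reactants: 24 methyl 1-acetoxy-4,10-dimethyl-8-methylidene-9-vinyl-trans-decalin-4-carboxylate
Product: 26 methyl 1-acetoxy-9-(2-hydroxyethyl)-4,10-dimethyl-8-methylidene-trans-decalin-4-carboxylate, via disiamylalkylborane 25 (not isolated)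
Conditions: Sia2BH (from BH3·SMe2 and 2-methylbut-2-ene), THF, 0 °C; then NaBO3·4H2O, H2O, rt
Reagents that add atoms: sodium perborate, [Na+].[O-]OB=O
Why: Hydroboration–oxidation; the bulky dialkylborane should add to the monosubstituted vinyl group, boron at terminal C12, much faster than to the hindered 1,1-disubstituted C8=C17 alkene, and perborate oxidises the C–B bond without cleaving the acetate.

Step 16
Reactants: 26 methyl 1-acetoxy-9-(2-hydroxyethyl)-4,10-dimethyl-8-methylidene-trans-decalin-4-carboxylate
Product: 27 methyl 1-acetoxy-4,10-dimethyl-8-methylidene-9-(2-oxoethyl)-trans-decalin-4-carboxylate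
Conditions: Dess–Martin periodinane, NaHCO3, CH2Cl2, 0 °C → rt
Reagents that add atoms: none
Why: Dess–Martin oxidation of the primary alcohol to the aldehyde under buffered conditions that leave the exocyclic alkene in place.

Step 17
Reactants: 27 methyl 1-acetoxy-4,10-dimethyl-8-methylidene-9-(2-oxoethyl)-trans-decalin-4-carboxylate; 28 2-(triphenylphosphoranylidene)propanal
Product: 29 methyl 1-acetoxy-4,10-dimethyl-8-methylidene-9-[(2E)-3-methyl-4-oxobut-2-en-1-yl]-trans-decalin-4-carboxylate
Conditions: 28, PhMe, 80 °C
Reagents that add atoms: 2-(triphenylphosphoranylidene)propanal 28, CC(C=O)=P(c1ccccc1)(c1ccccc1)c1ccccc1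
Why: Wittig reaction with a stabilised ylide, which should give the (E)-2-methyl enal (C12=C13) and not react further with the less electrophilic product.

Step 18
Reactants: 29 methyl 1-acetoxy-4,10-dimethyl-8-methylidene-9-[(2E)-3-methyl-4-oxobut-2-en-1-yl]-trans-decalin-4-carboxylate; 30 methyltriphenylphosphonium bromide
Product: 31 methyl (1R,4S,4aS,5R,8aS)-4-(acetyloxy)-1,4a-dimethyl-6-methylidene-5-[(2E)-3-methylpenta-2,4-dien-1-yl]decahydronaphthalene-1-carboxylate (the target)
Conditions: 30, KOtBu, THF, 0 °C; then 29, −78 → 0 °C
Reagents that add atoms: methyltriphenylphosphonium bromide 30, C[P+](c1ccccc1)(c1ccccc1)c1ccccc1.[Br-]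
Why: Wittig methylenation of the enal completes the diene (C14=C15) without touching the C12=C13 geometry; the aldehyde reacts much faster than the hindered acetate and ester at low temperature.

## Compound list

1 | 2-methylcyclohex-2-en-1-one | CC1=CCCCC1=O | starting material
2 | isopropenylmagnesium bromide | CC(=C)[Mg]Br | starting material
3 | acetaldehyde | CC=O | starting material
4 | bromomagnesium (3R)-2-methyl-3-(prop-1-en-2-yl)cyclohex-1-en-1-olate | CC(=C)[C@H]1CCCC(O[Mg]Br)=C1C | intermediate
5 | (2S,3R)-2-(1-hydroxyethyl)-2-methyl-3-(prop-1-en-2-yl)cyclohexan-1-one, carbinol epimers | CC(=C)[C@H]1CCCC(=O)[C@]1(C)C(C)O | intermediate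
6 | 1-[(6S,7R)-6-methyl-7-(prop-1-en-2-yl)-1,4-dioxaspiro[4.5]decan-6-yl]ethan-1-ol, carbinol epimers | CC(=C)[C@H]1CCCC2(OCCO2)[C@]1(C)C(C)O | intermediate
7 | 2-[(6S,7R)-6-(1-hydroxyethyl)-6-methyl-1,4-dioxaspiro[4.5]decan-7-yl]prop-2-en-1-ol, carbinol epimers | C=C(CO)[C@H]1CCCC2(OCCO2)[C@]1(C)C(C)O | intermediate
8 | 2-[(6S,7R)-6-acetyl-6-methyl-1,4-dioxaspiro[4.5]decan-7-yl]prop-2-enal | C=C(C=O)[C@H]1CCCC2(OCCO2)[C@]1(C)C(C)=O | intermediate
9 | 2-[(6S,7S)-6-acetyl-6-methyl-1,4-dioxaspiro[4.5]decan-7-yl]prop-2-enoic acid | C=C(C(=O)O)[C@H]1CCCC2(OCCO2)[C@]1(C)C(C)=O | intermediate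
10 | methyl 2-[(6S,7S)-6-acetyl-6-methyl-1,4-dioxaspiro[4.5]decan-7-yl]prop-2-enoate (acetyl trans to acrylate) | COC(=O)C(=C)[C@H]1CCCC2(OCCO2)[C@]1(C)C(C)=O | intermediate
11 | iodomethane | CI | starting material
12 | potassium enolate of the acetyl group of 10 | COC(=O)C(=C)[C@H]1CCCC2(OCCO2)[C@]1(C)C(=C)[O-].[K+] | intermediate
13 | potassium C4 ester enolate of the ring-closed trans-decalin | O1CCOC12CCC[C@H]3[C@@]2(C)C(=O)CCC3=C(OC)[O-].[K+] | intermediate
14 | methyl 9,9-(ethylenedioxy)-4,10-dimethyl-1-oxo-trans-decalin-4-carboxylate, ester axial and cis to C20 | O1CCOC12CCC[C@H]3[C@@]2(C)C(=O)CC[C@@]3(C)C(=O)OC | intermediate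
15 | methyl 9,9-(ethylenedioxy)-1-hydroxy-4,10-dimethyl-trans-decalin-4-carboxylate, OH equatorial and cis to C20 | O1CCOC12CCC[C@H]3[C@@]2(C)[C@@H](O)CC[C@@]3(C)C(=O)OC | intermediate
16 | methyl 1-acetoxy-9,9-(ethylenedioxy)-4,10-dimethyl-trans-decalin-4-carboxylate | O1CCOC12CCC[C@H]3[C@@]2(C)[C@@H](OC(C)=O)CC[C@@]3(C)C(=O)OC | intermediate
17 | methyl 1-acetoxy-4,10-dimethyl-9-oxo-trans-decalin-4-carboxylate | O=C1CCC[C@H]2[C@@]1(C)[C@@H](OC(C)=O)CC[C@@]2(C)C(=O)OC | intermediate
18 | methyl 1-acetoxy-9-bromo-8-formyl-4,10-dimethyl-trans-octal-8-ene-4-carboxylate | BrC1=C(C=O)CC[C@H]2[C@@]1(C)[C@@H](OC(C)=O)CC[C@@]2(C)C(=O)OC | intermediate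
19 | 4,4,5,5-tetramethyl-2-vinyl-1,3,2-dioxaborolane | C=CB1OC(C)(C)C(C)(C)O1 | starting material
20 | methyl 1-acetoxy-8-formyl-4,10-dimethyl-9-vinyl-trans-octal-8-ene-4-carboxylate | C=CC1=C(C=O)CC[C@H]2[C@@]1(C)[C@@H](OC(C)=O)CC[C@@]2(C)C(=O)OC | intermediate
21 | (E)-tosylhydrazone of 20 at C17 | C=CC1=C(/C=N/NS(=O)(=O)c3ccc(C)cc3)CC[C@H]2[C@@]1(C)[C@@H](OC(C)=O)CC[C@@]2(C)C(=O)OC | intermediate
22 | allylic N'-tosylhydrazine from reduction of 21 | C=CC1=C(CNNS(=O)(=O)c3ccc(C)cc3)CC[C@H]2[C@@]1(C)[C@@H](OC(C)=O)CC[C@@]2(C)C(=O)OC | intermediate
23 | allylic diazene | C=CC1=C(CN=N)CC[C@H]2[C@@]1(C)[C@@H](OC(C)=O)CC[C@@]2(C)C(=O)OC | intermediate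
24 | methyl 1-acetoxy-4,10-dimethyl-8-methylidene-9-vinyl-trans-decalin-4-carboxylate, H9 axial | C=C[C@@H]1C(=C)CC[C@H]2[C@@]1(C)[C@@H](OC(C)=O)CC[C@@]2(C)C(=O)OC | intermediate
25 | C12 bis(3-methylbutan-2-yl)borane adduct of 24 | CC(C)C(C)B(CC[C@@H]1C(=C)CC[C@H]2[C@@]1(C)[C@@H](OC(C)=O)CC[C@@]2(C)C(=O)OC)C(C)C(C)C | intermediate
26 | methyl 1-acetoxy-9-(2-hydroxyethyl)-4,10-dimethyl-8-methylidene-trans-decalin-4-carboxylate | OCC[C@@H]1C(=C)CC[C@H]2[C@@]1(C)[C@@H](OC(C)=O)CC[C@@]2(C)C(=O)OC | intermediate
27 | methyl 1-acetoxy-4,10-dimethyl-8-methylidene-9-(2-oxoethyl)-trans-decalin-4-carboxylate | O=CC[C@@H]1C(=C)CC[C@H]2[C@@]1(C)[C@@H](OC(C)=O)CC[C@@]2(C)C(=O)OC | intermediate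
28 | 2-(triphenylphosphoranylidene)propanal | CC(C=O)=P(c1ccccc1)(c1ccccc1)c1ccccc1 | starting material
29 | methyl 1-acetoxy-4,10-dimethyl-8-methylidene-9-[(2E)-3-methyl-4-oxobut-2-en-1-yl]-trans-decalin-4-carboxylate | O=C/C(C)=C/C[C@@H]1C(=C)CC[C@H]2[C@@]1(C)[C@@H](OC(C)=O)CC[C@@]2(C)C(=O)OC | intermediate
30 | methyltriphenylphosphonium bromide | C[P+](c1ccccc1)(c1ccccc1)c1ccccc1.[Br-] | starting material
31 | methyl (1R,4S,4aS,5R,8aS)-4-(acetyloxy)-1,4a-dimethyl-6-methylidene-5-[(2E)-3-methylpenta-2,4-dien-1-yl]decahydronaphthalene-1-carboxylate; (1S,4R,5S,9R,10S) in labdane numbering | C=C/C(C)=C/C[C@@H]1C(=C)CC[C@H]2[C@@]1(C)[C@@H](OC(C)=O)CC[C@@]2(C)C(=O)OC | target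

## Step count and least certain steps

Total: 18 steps. Longest linear sequence: 18 steps, from 1 to 31; 2, 3, 11, 19, 28 and 30 are commercial and enter directly.

**Step 7 (key step).** The most likely failure is proton exchange between ester enolate 13 and the new C2 methylene (or unreacted 10) before the methylation. The ketone enolate is the more stable one, so this would lead to methylation at C2 or to a product without the C18 methyl. Ring closure onto the ester carbonyl is a second possibility. The fallback separates the two events. From 10, a catalytic amount of KOtBu in tBuOH/THF should close ring A under equilibrium control to methyl 9,9-(ethylenedioxy)-10-methyl-1-oxo-trans-decalin-4-carboxylate F1 (both C4 epimers). NaBH4 then reduces C1 to the equatorial hydroxy ester F2. LiN(iPr)2 (2.2 equiv) makes the alkoxide ester enolate, which is methylated by 11 from the equatorial face. The route is rejoined at 15.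

**Step 1.** The most likely failure is low enantioselectivity. Alkenyl Grignard reagents and 2-substituted enones both lie at the edge of the scope of the copper–diphosphine system, and the ligand-free background addition is racemic. The fallback is resolution. From 1, 2 and 3 with CuBr·SMe2 alone, the racemic aldol adduct F3 is made and taken through steps 2 to 5 unchanged. This gives racemic hydroxy ketal F4, racemic diol F5, racemic keto enal F6 and racemic keto acid F7. F7 is resolved by fractional crystallisation of its (S)-1-phenylethylammonium salt F8 (or of the salt with the antipodal amine, whichever carries the wanted acid in the less soluble salt). Acidification returns the route at 9.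

**Step 3.** The most likely failure is attack of the selenium reagent at the ring methine C5–H, which gives a tertiary allylic alcohol, together with over-oxidation. The fallback changes the oxidation mode. From 6, mCPBA with NaHCO3 epoxidises the isopropenyl group to the 2-methyloxiranyl hydroxy ketal F9 (epimers at the epoxide carbon). Diethylaluminium 2,2,6,6-tetramethylpiperidide (3 equiv, PhMe, 0 °C) then removes a proton from the methyl group through a cyclic syn-elimination and opens the epoxide to the 2-substituted allyl alcohol. The route is rejoined at 7.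

**Step 11.** The most likely failure is that the reaction stalls before the hindered C9 oxygen is replaced, because C9 is next to quaternary C10, or that the acid formed causes partial loss of the acetate. The fallback makes the C8–C17 bond and the C9–Br bond in separate operations. From 17, tert-butoxybis(dimethylamino)methane in PhMe at 90 °C gives the 8-(dimethylaminomethylidene) ketone F10 under neutral conditions. Oxalyl bromide in CH2Cl2 at 0 °C then activates the vinylogous amide oxygen and delivers bromide to C9, and aqueous NaHCO3 hydrolyses the iminium salt. The route is rejoined at 18.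

**Step 15.** The most likely failure is poor chemoselectivity, with the borane also adding to the exocyclic C8=C17 alkene, since the vinyl group itself sits in a crowded position next to C10 and the C1 acetate. The fallback avoids hydroboration of the diene. From 24, cross-metathesis with 19 using second-generation Grubbs catalyst, RuCl2(=CHPh)(H2IMes)(PCy3), in CH2Cl2 at 40 °C should give the (E)-alkenylboronate F11, because the hindered 1,1-disubstituted alkene does not take part. NaBO3·4H2O then oxidises the C–B bond to the enol, which tautomerises to the aldehyde. The route is rejoined at 27.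

## Further compounds

F1 | step 7 | methyl 9,9-(ethylenedioxy)-10-methyl-1-oxo-trans-decalin-4-carboxylate, C4 epimers | O1CCOC12CCC[C@H]3[C@@]2(C)C(=O)CCC3C(=O)OC
F2 | step 7 | methyl 9,9-(ethylenedioxy)-1-hydroxy-10-methyl-trans-decalin-4-carboxylate, OH equatorial, C4 epimers | O1CCOC12CCC[C@H]3[C@@]2(C)[C@@H](O)CCC3C(=O)OC
F3 | step 1 | racemic 5 (relative configuration shown) | CC(=C)[C@H]1CCCC(=O)[C@]1(C)C(C)O
F4 | step 1 | racemic 6 (relative configuration shown) | CC(=C)[C@H]1CCCC2(OCCO2)[C@]1(C)C(C)O
F5 | step 1 | racemic 7 (relative configuration shown) | C=C(CO)[C@H]1CCCC2(OCCO2)[C@]1(C)C(C)O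
F6 | step 1 | racemic 8 (relative configuration shown) | C=C(C=O)[C@H]1CCCC2(OCCO2)[C@]1(C)C(C)=O
F7 | step 1 | racemic 9 (relative configuration shown) | C=C(C(=O)O)[C@H]1CCCC2(OCCO2)[C@]1(C)C(C)=O
F8 | step 1 | (S)-1-phenylethylammonium salt of 9 | C=C(C(=O)[O-])[C@H]1CCCC2(OCCO2)[C@]1(C)C(C)=O.C[C@H]([NH3+])c1ccccc1
F9 | step 3 | 1-[(6S,7S)-6-methyl-7-(2-methyloxiran-2-yl)-1,4-dioxaspiro[4.5]decan-6-yl]ethan-1-ol, epimers at the epoxide and carbinol carbons | CC1(CO1)[C@H]1CCCC2(OCCO2)[C@]1(C)C(C)O
F10 | step 11 | methyl 1-acetoxy-8-(dimethylaminomethylidene)-4,10-dimethyl-9-oxo-trans-decalin-4-carboxylate | O=C1C(=CN(C)C)CC[C@H]2[C@@]1(C)[C@@H](OC(C)=O)CC[C@@]2(C)C(=O)OC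
F11 | step 15 | methyl 1-acetoxy-4,10-dimethyl-8-methylidene-9-[(E)-2-(4,4,5,5-tetramethyl-1,3,2-dioxaborolan-2-yl)ethenyl]-trans-decalin-4-carboxylate | CC1(C)OB(/C=C/[C@@H]2C(=C)CC[C@H]3[C@@]2(C)[C@@H](OC(C)=O)CC[C@@]3(C)C(=O)OC)OC1(C)C
A1 | alternative 1 | trans-octalin silyl enol ether with the C8 methylene and a 2-(tert-butyldiphenylsilyloxy)ethyl group on C9 | CC(C)(C)[Si](c1ccccc1)(c1ccccc1)OCC[C@@H]1C(=C)CC[C@H]2[C@@]1(C)C(O[Si](C)(C)C(C)(C)C)=CC[C@@]2(C)C(=O)OC
A2 | alternative 1 | open-chain triene: methyl (Z)-2-methyl enoate tethered through C6–C9 to a (Z)-2-(tert-butyldimethylsilyloxy) diene | COC(=O)/C(C)=C\CCC(=C)[C@@H](CCO[Si](c1ccccc1)(c1ccccc1)C(C)(C)C)/C(C)=C(O[Si](C)(C)C(C)(C)C)/C=C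
A3 | alternative 2 | tricyclic alkylidene lactone | COC(=O)[C@]1(C)CC[C@H]2OC(=O)C3=C(CO[Si](C)(C)C(C)(C)C)CC=C1[C@@]23C
A4 | alternative 2 | 4-(tert-butyldimethylsilyloxy)but-2-ynoate of the 2-methyl-3-vinylcyclohex-2-enol bearing the C4 methyl and ester | COC(=O)[C@]1(C)CC[C@@H](OC(=O)C#CCO[Si](C)(C)C(C)(C)C)C(C)=C1C=C
A5 | alternative 3 | trans-decalin oxasilolane with C8 ketal | COC(=O)[C@]1(C)CC[C@@H]2O[Si](C)(C)C[C@@]23CC4(OCCO4)CC[C@H]13
A6 | alternative 3 | (bromomethyl)dimethylsilyl ether of the C1 allylic alcohol of the C5=C10 octalin with C8 ketal | COC(=O)[C@]1(C)CC[C@H](O[Si](C)(C)CBr)C2=C1CCC1(OCCO1)C2
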